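A direct plan would take the open-chain (2Z,6Z)-farnesal A1, built in four steps from two terpene alcohols, and chlorinate its terminal alkene to the racemic allylic chloride A2.
It would then close the ring at C1–C10 by a chromium-catalysed asymmetric allylation of the enal to the isopropenyl dienol A3, hydrogenate to the isopropyl dienol A4 and acylate.
Its weakest steps would be three.
The allylic chlorination of A1 would have to choose between two isolated trisubstituted alkenes, would be stopped short of full conversion, and would end four steps that create no stereocentre.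
The ring-closing allylation of A2 would make ring closure at high dilution, γ- versus α-attack, the cis C1/C10 relation and the absolute configuration all rest on one catalytic macrocyclisation without close precedent.
The hydrogenation of A3 would have to saturate one alkene out of three on the most precious intermediate, next to a free allylic alcohol.

Plan of the new route (ring atoms numbered as in the name of the target: C1 bears the ester oxygen, C10 the isopropyl group, the Z alkenes are C2=C3 and C6=C7):
The retrosynthesis cuts the ring bond C7–C8 first, then the ester C–O(acyl) bond, then C1–C10 of the open chain, then C6=C7 back to an aldehyde.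
Enabling feature: C7, an sp2 carbon of a Z alkene, is bonded to the CH2–CH2 bridge C8–C9, which ends at the stereocentre C10 next to the carbinol C1. C8–C9 is therefore a hydroborated vinyl group, and an anti-selective allylboration of the C1 aldehyde with an (E)-γ-isopropylallylboronate sets C1 and C10 and leaves exactly that vinyl group.
The arene is attached as the ester before any carbocycle exists. The ten-membered ring, the only ring made, closes last by a B-alkyl Suzuki–Miyaura coupling onto a Z alkenyl iodide.
No allylic chlorination is needed, because the chain comes from alkene cleavage of neryl acetate. Both stereocentres are set between two molecules through a closed six-membered transition state. The isopropyl group arrives saturated, so no alkene is hydrogenated and no free ring alcohol is made.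

Key step: step 10

Assumption: the (R)-configured phosphoric acid of step 7 is taken to direct the allyl group to the Re face of aldehyde 6, as with simple aryl and alkenyl aldehydes; if the opposite sense were found, the (S)-acid would be used.

Step 1
Reactants: 1 neryl acetate
Product: 3 (2Z)-3-methyl-6-oxohex-2-en-1-yl acetate, via ozonide 2 (not isolated)
Conditions: O3 (about 1 equiv, Sudan red end point), CH2Cl2, −78 °C; then PPh3 (1.1 equiv), −78 °C to 23 °C
Reagents that add atoms: ozone, [O-][O+]=O
Why: Selective ozonolysis with reductive work-up: ozone should attack the electron-rich isolated Me2C=CH alkene ahead of the alkene deactivated by the allylic acetate, so the Z alkene is kept and no stereocentre is formed.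

Step 2
Reactants: 3 (2Z)-3-methyl-6-oxohex-2-en-1-yl acetate
Product: 4 (2Z,6Z)-7-iodo-3-methylocta-2,6-dien-1-yl acetate
Conditions: EtPPh3I (1.5 equiv), n-BuLi (1.5 equiv), THF, 23 °C; I2 (1.45 equiv), −78 °C; NaN(SiMe3)2 (1.4 equiv), −20 °C; then 3, −78 °C to 0 °C
Reagents that add atoms: ethyltriphenylphosphonium iodide, CC[P+](c1ccccc1)(c1ccccc1)c1ccccc1.[I-]; iodine, II
Why: Stork–Zhao-type Wittig olefination: the α-iodo ylide made in the flask should add to the aldehyde under kinetic control to give the alkenyl iodide with chain and iodine cis (Z), which fixes the C6=C7 geometry of the target, while the acetate survives the cold ylide.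

Step 3
Reactants: 4 (2Z,6Z)-7-iodo-3-methylocta-2,6-dien-1-yl acetate
Product: 5 (2Z,6Z)-7-iodo-3-methylocta-2,6-dien-1-ol
Conditions: K2CO3 (0.2 equiv), MeOH, 0 °C to 23 °C
Reagents that add atoms: none
Why: Base-catalysed transesterification removes the primary acetate as methyl acetate and leaves the alkenyl iodide and both Z alkenes untouched.

Step 4
Reactants: 5 (2Z,6Z)-7-iodo-3-methylocta-2,6-dien-1-ol
Product: 6 (2Z,6Z)-7-iodo-3-methylocta-2,6-dienal
Conditions: TEMPO (0.1 equiv), PhI(OAc)2 (1.1 equiv), CH2Cl2, 0 °C to 23 °C, used promptly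
Reagents that add atoms: none
Why: Oxoammonium oxidation (TEMPO/PhI(OAc)2) of the allylic alcohol stops at the aldehyde under near-neutral conditions, so the Z enal should not isomerise and the alkenyl iodide is inert.

Step 5
Reactants: 7 3-methylbut-1-yne (1.3 equiv)
Product: 8 2-[(1E)-3-methylbut-1-en-1-yl]-4,4,5,5-tetramethyl-1,3,2-dioxaborolane
Conditions: pinacolborane (1.0 equiv), Cp2Zr(H)Cl (0.05 equiv), Et3N (0.1 equiv), neat, sealed vessel, 23 °C to 40 °C
Reagents that add atoms: pinacolborane, CC1(C)OBOC1(C)C
Why: Zirconium-hydride-catalysed syn hydroboration of a terminal alkyne places boron on the terminal carbon and gives the E alkenylboronate.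

Step 6
Reactants: 8 2-[(1E)-3-methylbut-1-en-1-yl]-4,4,5,5-tetramethyl-1,3,2-dioxaborolane
Product: 10 2-[(2E)-4-methylpent-2-en-1-yl]-4,4,5,5-tetramethyl-1,3,2-dioxaborolane, via boron ate complex 9 (not isolated)
Conditions: ClCH2I (1.3 equiv), n-BuLi (1.2 equiv, added last), THF, −78 °C; then 23 °C, 12 h
Reagents that add atoms: chloroiodomethane, ClCI
Why: Matteson homologation: chloromethyllithium adds to boron and 1,2-migration of the alkenyl group with loss of chloride inserts one CH2 with retention of the E geometry, giving a pinacol allylboronate that resists 1,3-boron shift.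

Step 7
Reactants: 6 (2Z,6Z)-7-iodo-3-methylocta-2,6-dienal; 10 2-[(2E)-4-methylpent-2-en-1-yl]-4,4,5,5-tetramethyl-1,3,2-dioxaborolane (1.3 equiv)
Product: 12 (3R,4R,5Z,9Z)-10-iodo-6-methyl-3-(propan-2-yl)undeca-1,5,9-trien-4-ol, via borate ester 11 (not isolated)
Conditions: (R)-3,3'-bis(2,4,6-triisopropylphenyl)-1,1'-binaphthyl-2,2'-diyl hydrogen phosphate (0.05 equiv), 4 Å molecular sieves, toluene, −30 °C; then aq NaHCO3
Reagents that add atoms: none
Why: Chiral-phosphoric-acid-catalysed allylboration through a closed chair (Zimmerman–Traxler) transition state: the E geometry of 10 places the isopropyl group equatorial and should give the anti C3/C4 pair, while the acid, hydrogen-bonded to a boronate oxygen and to the formyl hydrogen, directs attack to the Re face of 6 and so fixes both centres as R,R; γ-attack leaves the vinyl group needed for ring closure.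

Step 8
Reactants: 13 vanillic acid
Product: 15 3-methoxy-4-[(triisopropylsilyl)oxy]benzoic acid, via bis-silyl compound 14 (not isolated)
Conditions: i-Pr3SiCl (2.3 equiv), imidazole (5 equiv), DMF, 23 °C; then THF–H2O–AcOH, 23 °C
Reagents that add atoms: triisopropylsilyl chloride, CC(C)[Si](Cl)(C(C)C)C(C)C
Why: Silylation of both acidic OH groups followed by selective hydrolysis of the much more labile silyl ester leaves the aryl silyl ether in place.

Step 9
Reactants: 12 (3R,4R,5Z,9Z)-10-iodo-6-methyl-3-(propan-2-yl)undeca-1,5,9-trien-4-ol; 15 3-methoxy-4-[(triisopropylsilyl)oxy]benzoic acid (1.3 equiv)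
Product: 16 (3R,4R,5Z,9Z)-10-iodo-6-methyl-3-(propan-2-yl)undeca-1,5,9-trien-4-yl 3-methoxy-4-[(triisopropylsilyl)oxy]benzoate
Conditions: N,N'-diisopropylcarbodiimide (1.5 equiv), DMAP (0.3 equiv), CH2Cl2, 0 °C to 23 °C
Reagents that add atoms: none
Why: Steglich esterification acylates the oxygen without breaking the C–O bond of the allylic alcohol, so both stereocentres are retained.

Step 10
Reactants: 16 (3R,4R,5Z,9Z)-10-iodo-6-methyl-3-(propan-2-yl)undeca-1,5,9-trien-4-yl 3-methoxy-4-[(triisopropylsilyl)oxy]benzoate
Product: 18 (1R,2Z,6Z,10S)-3,7-dimethyl-10-(propan-2-yl)cyclodeca-2,6-dien-1-yl 3-methoxy-4-[(triisopropylsilyl)oxy]benzoate, via alkylborane 17 (not isolated)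
Conditions: 9-borabicyclo[3.3.1]nonane dimer (1.5 equiv B–H), THF, 0 °C to 23 °C; then added over 12 h to PdCl2(dppf) (0.15 equiv; dppf = 1,1'-bis(diphenylphosphino)ferrocene), AsPh3 (0.3 equiv), K3PO4 (3 equiv, 3 M in H2O), THF–DMF, 45 °C, final concentration about 2 mM
Reagents that add atoms: none
Why: The borane adds anti-Markovnikov to the only monosubstituted alkene (both trisubstituted alkenes, the alkenyl iodide and the ester are inert) to give the primary alkylborane 17; zerovalent palladium then inserts into the C–I bond with retention, the base-activated borate transfers its primary alkyl group to divalent palladium, and reductive elimination forms the C7–C8 bond. The closest known reaction types are the intramolecular B-alkyl Suzuki–Miyaura closure of nine- to twelve-membered carbocycles onto trisubstituted alkenyl iodides and the intermolecular coupling of (Z)-2-iodoalk-2-enes to Z-trisubstituted alkenes. The ten-membered ring is closed by joining the two chain ends through a C(sp3)–C(sp2) bond, so that the C6=C7 alkene ends up inside the ring. No stereocentre is made: C1 and C10 come from step 7 (the C10 descriptor changes from R to S only because the vinyl group becomes a CH2 chain), and the C6=C7 geometry is carried over by the stereoretentive oxidative addition and reductive elimination. The step needs cyclisation to beat oligomerisation, which the two Z alkenes (they bend the chain so that C7 and C8 can meet) and slow addition to a low stationary concentration should secure, and it needs the alkenyl iodide to react before the secondary allylic benzoate, which the much faster insertion into C–I should secure.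

Step 11
Reactants: 18 (1R,2Z,6Z,10S)-3,7-dimethyl-10-(propan-2-yl)cyclodeca-2,6-dien-1-yl 3-methoxy-4-[(triisopropylsilyl)oxy]benzoate
Product: 19 (1R,2Z,6Z,10S)-3,7-dimethyl-10-(propan-2-yl)cyclodeca-2,6-dien-1-yl 4-hydroxy-3-methoxybenzoate
Conditions: Bu4NF (1.2 equiv), AcOH (1.2 equiv), THF, 0 °C
Reagents that add atoms: none
Why: Fluoride-mediated desilylation of the aryl silyl ether under acetic acid buffering should leave the secondary benzoate and the acid-sensitive cyclodeca-1,5-diene untouched.

Compound list
1 | neryl acetate, (2Z)-3,7-dimethylocta-2,6-dien-1-yl acetate | CC(=O)OC/C=C(/C)CCC=C(C)C | starting material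
2 | ozonide of 1 at the terminal alkene, (2Z)-5-(5,5-dimethyl-1,2,4-trioxolan-3-yl)-3-methylpent-2-en-1-yl acetate (racemic at the trioxolane carbon) | CC(=O)OC/C=C(/C)CCC1OOC(C)(C)O1 | intermediate
3 | (2Z)-3-methyl-6-oxohex-2-en-1-yl acetate | CC(=O)OC/C=C(/C)CCC=O | intermediate
4 | (2Z,6Z)-7-iodo-3-methylocta-2,6-dien-1-yl acetate | CC(=O)OC/C=C(/C)CC/C=C(/C)I | intermediate
5 | (2Z,6Z)-7-iodo-3-methylocta-2,6-dien-1-ol | OC/C=C(/C)CC/C=C(/C)I | intermediate
6 | (2Z,6Z)-7-iodo-3-methylocta-2,6-dienal | O=C/C=C(/C)CC/C=C(/C)I | intermediate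
7 | 3-methylbut-1-yne | CC(C)C#C | starting material
8 | 2-[(1E)-3-methylbut-1-en-1-yl]-4,4,5,5-tetramethyl-1,3,2-dioxaborolane | CC(C)/C=C/B1OC(C)(C)C(C)(C)O1 | intermediate
9 | lithium (chloromethyl)[(1E)-3-methylbut-1-en-1-yl](pinacolato)borate | [Li+].CC(C)/C=C/[B-]1(CCl)OC(C)(C)C(C)(C)O1 | intermediate
10 | 2-[(2E)-4-methylpent-2-en-1-yl]-4,4,5,5-tetramethyl-1,3,2-dioxaborolane | CC(C)/C=C/CB1OC(C)(C)C(C)(C)O1 | intermediate
11 | 2-{[(3R,4R,5Z,9Z)-10-iodo-6-methyl-3-(propan-2-yl)undeca-1,5,9-trien-4-yl]oxy}-4,4,5,5-tetramethyl-1,3,2-dioxaborolane | CC1(C)OB(O[C@@H](/C=C(/C)CC/C=C(/C)I)[C@@H](C=C)C(C)C)OC1(C)C | intermediate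
12 | (3R,4R,5Z,9Z)-10-iodo-6-methyl-3-(propan-2-yl)undeca-1,5,9-trien-4-ol (OH and isopropyl anti along the chain) | O[C@@H](/C=C(/C)CC/C=C(/C)I)[C@@H](C=C)C(C)C | intermediate
13 | vanillic acid, 4-hydroxy-3-methoxybenzoic acid | COc1cc(C(=O)O)ccc1O | starting material
14 | triisopropylsilyl 3-methoxy-4-[(triisopropylsilyl)oxy]benzoate | COc1cc(C(=O)O[Si](C(C)C)(C(C)C)C(C)C)ccc1O[Si](C(C)C)(C(C)C)C(C)C | intermediate
15 | 3-methoxy-4-[(triisopropylsilyl)oxy]benzoic acid | COc1cc(C(=O)O)ccc1O[Si](C(C)C)(C(C)C)C(C)C | intermediate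
16 | (3R,4R,5Z,9Z)-10-iodo-6-methyl-3-(propan-2-yl)undeca-1,5,9-trien-4-yl 3-methoxy-4-[(triisopropylsilyl)oxy]benzoate | COc1cc(C(=O)O[C@@H](/C=C(/C)CC/C=C(/C)I)[C@@H](C=C)C(C)C)ccc1O[Si](C(C)C)(C(C)C)C(C)C | intermediate
17 | (3S,4R,5Z,9Z)-1-(9-borabicyclo[3.3.1]nonan-9-yl)-10-iodo-6-methyl-3-(propan-2-yl)undeca-5,9-dien-4-yl 3-methoxy-4-[(triisopropylsilyl)oxy]benzoate | COc1cc(C(=O)O[C@@H](/C=C(/C)CC/C=C(/C)I)[C@@H](CCB2C3CCCC2CCC3)C(C)C)ccc1O[Si](C(C)C)(C(C)C)C(C)C | intermediate
18 | (1R,2Z,6Z,10S)-3,7-dimethyl-10-(propan-2-yl)cyclodeca-2,6-dien-1-yl 3-methoxy-4-[(triisopropylsilyl)oxy]benzoate (ester oxygen and isopropyl cis on the ring) | COc1cc(C(=O)O[C@H]2/C=C(/C)CC/C=C(/C)CC[C@H]2C(C)C)ccc1O[Si](C(C)C)(C(C)C)C(C)C | intermediate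
19 | (1R,2Z,6Z,10S)-3,7-dimethyl-10-(propan-2-yl)cyclodeca-2,6-dien-1-yl 4-hydroxy-3-methoxybenzoate | COc1cc(C(=O)O[C@H]2/C=C(/C)CC/C=C(/C)CC[C@H]2C(C)C)ccc1O | target

Total step count: 11. Longest linear sequence: 8 steps (steps 1, 2, 3, 4, 7, 9, 10, 11, from neryl acetate).

Steps most likely to fail:

Step 10. Ring closure may lose to oligomerisation, the borane may be protodeboronated before transmetalation, or zerovalent palladium may ionise the allylic benzoate. Fallback: the boron nucleophile and the basic aqueous medium are replaced by an organozinc made by insertion. Setting out from 16, hydroboration as before but with oxidative work-up (NaBO3·4H2O) would give the primary alcohol (3S,4R,5Z,9Z)-1-hydroxy-10-iodo-6-methyl-3-(propan-2-yl)undeca-5,9-dien-4-yl 3-methoxy-4-[(triisopropylsilyl)oxy]benzoate F1. Iodination (I2, PPh3, imidazole, CH2Cl2, 0 °C) would give the primary iodide, the 1,10-diiodo analogue F2. Zinc insertion (Zn dust, LiCl, THF, 25 °C), selective for the alkyl over the alkenyl iodide, would give the alkylzinc iodide F3. Slow addition of F3 to Pd(PPh3)4 in THF would close the ring by an intramolecular Negishi coupling under anhydrous, base-free conditions and rejoin the route at 18.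

Step 7. Facial selectivity under catalyst control may be poor with the hindered γ-isopropyl reagent, or a slow reaction may allow Z-to-E isomerisation of the enal. Fallback: setting out from 6 and 10, the allylboration would be run without catalyst (toluene, 23 °C). This keeps the chair transition state and the anti relation but gives 12 together with its mirror image, the (3S,4S) alcohol F4. Esterification as in step 9 would give 16 and the (3S,4S) ester F5, which would be separated by preparative chromatography on a chiral stationary phase; the route is rejoined at 16.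

Step 2. The iodo-ylide olefination may give incomplete Z selectivity or lose iodine from the ylide. Fallback: the alkenyl halide is built in two stereodefined stages. Setting out from 3, Corey–Fuchs olefination (CBr4, PPh3, CH2Cl2, 0 °C) would give the dibromoalkene (2Z)-7,7-dibromo-3-methylhepta-2,6-dien-1-yl acetate F6. Palladium-catalysed mono-methylation (MeZnCl, PdCl2[bis(2-diphenylphosphinophenyl) ether], THF, 0 °C), which takes place at the bromine trans to the chain, would give the alkenyl bromide (2Z,6Z)-7-bromo-3-methylocta-2,6-dien-1-yl acetate F7. Copper-catalysed halogen exchange with retention (CuI, NaI, N,N'-dimethylethane-1,2-diamine, dioxane, 110 °C) would then rejoin the route at 4.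

Further compounds
F1 | step 10 | (3S,4R,5Z,9Z)-1-hydroxy-10-iodo-6-methyl-3-(propan-2-yl)undeca-5,9-dien-4-yl 3-methoxy-4-[(triisopropylsilyl)oxy]benzoate | COc1cc(C(=O)O[C@@H](/C=C(/C)CC/C=C(/C)I)[C@@H](CCO)C(C)C)ccc1O[Si](C(C)C)(C(C)C)C(C)C
F2 | step 10 | (3S,4R,5Z,9Z)-1,10-diiodo-6-methyl-3-(propan-2-yl)undeca-5,9-dien-4-yl 3-methoxy-4-[(triisopropylsilyl)oxy]benzoate | COc1cc(C(=O)O[C@@H](/C=C(/C)CC/C=C(/C)I)[C@@H](CCI)C(C)C)ccc1O[Si](C(C)C)(C(C)C)C(C)C
F3 | step 10 | iodo{(3S,4R,5Z,9Z)-10-iodo-4-({3-methoxy-4-[(triisopropylsilyl)oxy]benzoyl}oxy)-6-methyl-3-(propan-2-yl)undeca-5,9-dien-1-yl}zinc | COc1cc(C(=O)O[C@@H](/C=C(/C)CC/C=C(/C)I)[C@@H](CC[Zn]I)C(C)C)ccc1O[Si](C(C)C)(C(C)C)C(C)C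
F4 | step 7 | (3S,4S,5Z,9Z)-10-iodo-6-methyl-3-(propan-2-yl)undeca-1,5,9-trien-4-ol | O[C@H](/C=C(/C)CC/C=C(/C)I)[C@H](C=C)C(C)C
F5 | step 7 | (3S,4S,5Z,9Z)-10-iodo-6-methyl-3-(propan-2-yl)undeca-1,5,9-trien-4-yl 3-methoxy-4-[(triisopropylsilyl)oxy]benzoate | COc1cc(C(=O)O[C@H](/C=C(/C)CC/C=C(/C)I)[C@H](C=C)C(C)C)ccc1O[Si](C(C)C)(C(C)C)C(C)C
F6 | step 2 | (2Z)-7,7-dibromo-3-methylhepta-2,6-dien-1-yl acetate | CC(=O)OC/C=C(/C)CCC=C(Br)Br
F7 | step 2 | (2Z,6Z)-7-bromo-3-methylocta-2,6-dien-1-yl acetate | CC(=O)OC/C=C(/C)CC/C=C(/C)Br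
A1 | direct plan | (2Z,6Z)-farnesal, (2Z,6Z)-3,7,11-trimethyldodeca-2,6,10-trienal | CC(C)=CCC/C(C)=C\CC/C(C)=C\C=O
A2 | direct plan | (2Z,6Z)-10-chloro-3,7,11-trimethyldodeca-2,6,11-trienal (racemic at C10) | C=C(C)C(Cl)CC/C(C)=C\CC/C(C)=C\C=O
A3 | direct plan | (1S,2Z,6Z,10S)-3,7-dimethyl-10-(prop-1-en-2-yl)cyclodeca-2,6-dien-1-ol | O[C@H]1/C=C(/C)CC/C=C(/C)CC[C@H]1C(C)=C
A4 | direct plan | (1R,2Z,6Z,10S)-3,7-dimethyl-10-(propan-2-yl)cyclodeca-2,6-dien-1-ol | O[C@H]1/C=C(/C)CC/C=C(/C)CC[C@H]1C(C)C
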